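**Retrosynthetic overview**
1. The target is a 5,7-dihydroxyisoflavone whose B ring is a 2,2-dimethylchroman-8-ol attached through its C5 (pyran O on C3', pyran CH2 on C2', free OH on C4'); the last operation only removes two A-ring benzyl ethers.
2. Key disconnection: the pyran ring (O–CMe2–CH2–CH2–C2'–C3') is traced back to the five-membered oxolane ring of a 1-oxaspiro[4.5]deca-7,9-dien-6-one (spiro carbon = C3', carbonyl = C4'). A 1,2-shift of the ring CH2 from C3' to C2' expands it by one atom, and the spirodienone is made in the same flask by oxidative dearomatisation of the 4'-hydroxy-3'-(3-hydroxy-3-methylbutyl)isoflavone 15.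
3. Enabling feature: the free 4'-OH lies ortho to the pyran oxygen on C3', and the next ring carbon C2' carries the pyran C4 methylene; this C4'(OH)/C3'(O)/C2'(CH2) triad is the retron of a protonated cyclohexa-2,4-dienone bearing O and CH2 on the sp3 carbon next to the carbonyl.
4. Compound 15 is cut at C3–C1' (Suzuki coupling) into 3-iodochromone 14 (from phloroacetophenone by enaminone iodocyclisation) and arylboronate 7 (from dihydrocoumarin by MeMgBr addition, para-bromination and borylation).
5. Ring order: the A and B benzene rings are bought; the pyranone ring C is closed in step 6; the oxolane spiro ring and then the pyran ring are formed in step 8.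

Key step: step 8

Remark: the target has no stereocentre, so no stereocontrol is needed. Isoflavone locants (C2–C8, C1'–C6') are used for the B-ring positions throughout.

**Step 1**
Reactants: 1 3,4-dihydrocoumarin (chroman-2-one); 2 methylmagnesium bromide
Product: 3 2-(3-hydroxy-3-methylbutyl)phenol
Conditions: MeMgBr (3 equiv), THF, 0 °C to rt; then cold 1 M HCl
Reagents that add atoms: methylmagnesium bromide, C[Mg]Br
Why: Double Grignard addition to the lactone carbonyl should open the ring and deliver the tertiary carbinol and the free phenol, the classical conversion of dihydrocoumarins.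

**Step 2**
Reactants: 3 2-(3-hydroxy-3-methylbutyl)phenol; 4 N-bromosuccinimide
Product: 5 4-bromo-2-(3-hydroxy-3-methylbutyl)phenol
Conditions: NBS (1.0 equiv), MeCN, −10 to 0 °C
Reagents that add atoms: N-bromosuccinimide, O=C1CCC(=O)N1Br
Why: Electrophilic aromatic bromination of an ortho-alkylphenol should go para to the hydroxyl, the most activated and least hindered position, and the tertiary alcohol is inert.

**Step 3**
Reactants: 5 4-bromo-2-(3-hydroxy-3-methylbutyl)phenol; 6 bis(pinacolato)diboron
Product: 7 2-(3-hydroxy-3-methylbutyl)-4-(4,4,5,5-tetramethyl-1,3,2-dioxaborolan-2-yl)phenol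
Conditions: B2pin2 (1.2 equiv), PdCl2(dppf) (3 mol%), KOAc (3 equiv), 1,4-dioxane, 85 °C
Reagents that add atoms: bis(pinacolato)diboron, CC1(C)OB(OC1(C)C)B1OC(C)(C)C(C)(C)O1
Why: Miyaura borylation of the aryl bromide; acetate is too weak a base to start Suzuki homocoupling, and free phenols and tertiary alcohols are tolerated.

**Step 4**
Reactants: 8 2',4',6'-trihydroxyacetophenone; 9 benzyl bromide
Product: 10 1-[2,4-bis(benzyloxy)-6-hydroxyphenyl]ethanone
Conditions: BnBr (2.05 equiv), K2CO3 (2.2 equiv), DMF, rt
Reagents that add atoms: benzyl bromide, BrCc1ccccc1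
Why: Williamson etherification; one ortho hydroxyl stays locked in a hydrogen bond to the acetyl carbonyl and is alkylated last, so two equivalents should give the 2,4-dibenzyl ether.

**Step 5**
Reactants: 10 1-[2,4-bis(benzyloxy)-6-hydroxyphenyl]ethanone; 11 N,N-dimethylformamide dimethyl acetal
Product: 12 (E)-1-[2,4-bis(benzyloxy)-6-hydroxyphenyl]-3-(dimethylamino)prop-2-en-1-one
Conditions: DMF-DMA (3 equiv), toluene, 95 °C
Reagents that add atoms: N,N-dimethylformamide dimethyl acetal, COC(OC)N(C)C
Why: Condensation of the methyl ketone with the amide acetal should give the (E)-enaminone, the standard first stage of the 3-iodochromone synthesis.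

**Step 6**
Reactants: 12 (E)-1-[2,4-bis(benzyloxy)-6-hydroxyphenyl]-3-(dimethylamino)prop-2-en-1-one; 13 iodine
Product: 14 5,7-bis(benzyloxy)-3-iodo-4H-chromen-4-one
Conditions: I2 (1.2 equiv), CHCl3, rt
Reagents that add atoms: iodine, II
Why: Iodination of the enaminone α-carbon, 6-exo-trig attack of the phenol on the iminium carbon and loss of dimethylamine should close the pyranone ring (iodine-mediated enaminone cyclisation to 3-iodochromones).

**Step 7**
Reactants: 14 5,7-bis(benzyloxy)-3-iodo-4H-chromen-4-one; 7 2-(3-hydroxy-3-methylbutyl)-4-(4,4,5,5-tetramethyl-1,3,2-dioxaborolan-2-yl)phenol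
Product: 15 5,7-bis(benzyloxy)-3-[4-hydroxy-3-(3-hydroxy-3-methylbutyl)phenyl]-4H-chromen-4-one
Conditions: Pd(dppf)Cl2 (5 mol%), Na2CO3 (2 M aq, 2.5 equiv), DME, 70 °C
Reagents that add atoms: none
Why: Suzuki–Miyaura coupling of a 3-iodochromone with an arylboronate is the standard isoflavone C3–C1' bond formation and tolerates the free phenol and tertiary alcohol.

**Step 8**
Reactants: 15 5,7-bis(benzyloxy)-3-[4-hydroxy-3-(3-hydroxy-3-methylbutyl)phenyl]-4H-chromen-4-one
Product: 17 5,7-bis(benzyloxy)-3-(8-hydroxy-2,2-dimethylchroman-5-yl)-4H-chromen-4-one, via oxaspirodienone 16 (not isolated)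
Conditions: PhI(OAc)2 (1.0 equiv, slow addition), CH2Cl2/(CF3)2CHOH (4:1), 0.02 M, −20 °C; then TFA (10 equiv), −20 °C to rt
Reagents that add atoms: none
Why: Proposed new method: the 4'-phenol should exchange onto iodine(III) and, on loss of PhI and acetate, be captured at the ortho carbon C3' by the tethered tertiary hydroxyl to give the cyclohexa-2,4-dienone 16, whose protonation by TFA puts positive charge on C2' so that the oxolane CH2 shifts from the spiro carbon C3' to C2' (dienone–phenol rearrangement, pushed by the ether oxygen lone pair, which leaves an oxocarbenium ion at C3'), and loss of the C2' proton restores the arene. The closest known reaction types are the hypervalent-iodine ortho-spirocyclisation of phenols carrying a hydroxyalkyl or carboxyalkyl arm and the acid-catalysed ring-expanding dienone–phenol rearrangement of spiro[4.5]decadienones and of para-quinol spiro ethers (1-oxaspiro[4.5]deca-6,9-dien-8-ones to chroman-6-ols); what has not been shown is this shift in an ortho-quinol spiro ether. The oxolane ring closes 5-exo-trig by O-attack on the ring carbon C3', and the pyran ring is not closed as such but grows out of the oxolane by the 1,2-carbon shift (five to six ring atoms). The only new stereocentre, the spiro carbon of 16, forms as a racemate and is erased when C3' becomes aromatic. The step needs ortho rather than para capture, which the intramolecular five-ring closure should secure because capture at the para carbon C1' would require an external nucleophile that the fluoroalcohol medium does not offer; it also needs carbon rather than oxygen migration, which is favoured because only the CH2 shift leaves the cation on an oxygen-bearing carbon and C2' is the only cationic carbon next to the spiro centre. One equivalent of oxidant at −20 °C should leave the benzyl ethers, the chromone and the acyl-deactivated A ring untouched, and the acid is added only after the oxidant is spent so that the product phenol is not oxidised further.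

**Step 9**
Reactants: 17 5,7-bis(benzyloxy)-3-(8-hydroxy-2,2-dimethylchroman-5-yl)-4H-chromen-4-one
Product: 18 5,7-dihydroxy-3-(8-hydroxy-2,2-dimethylchroman-5-yl)-4H-chromen-4-one
Conditions: H2 (1 atm), 10% Pd/C, EtOAc/MeOH, rt, stopped when both benzyl ethers are cleaved
Reagents that add atoms: none
Why: Catalytic hydrogenolysis of aryl benzyl ethers should free the 5- and 7-hydroxyls while the chroman ether, the phenol and the chromone survive a short exposure.

**Compound list**
1 | 3,4-dihydrocoumarin (chroman-2-one) | O=C1CCc2ccccc2O1 | starting material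
2 | methylmagnesium bromide | C[Mg]Br | starting material
3 | 2-(3-hydroxy-3-methylbutyl)phenol | CC(C)(O)CCc1ccccc1O | intermediate
4 | N-bromosuccinimide | O=C1CCC(=O)N1Br | starting material
5 | 4-bromo-2-(3-hydroxy-3-methylbutyl)phenol | CC(C)(O)CCc1cc(Br)ccc1O | intermediate
6 | bis(pinacolato)diboron | CC1(C)OB(OC1(C)C)B1OC(C)(C)C(C)(C)O1 | starting material
7 | 2-(3-hydroxy-3-methylbutyl)-4-(4,4,5,5-tetramethyl-1,3,2-dioxaborolan-2-yl)phenol | CC(C)(O)CCc1cc(B2OC(C)(C)C(C)(C)O2)ccc1O | intermediate
8 | 2',4',6'-trihydroxyacetophenone | CC(=O)c1c(O)cc(O)cc1O | starting material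
9 | benzyl bromide | BrCc1ccccc1 | starting material
10 | 1-[2,4-bis(benzyloxy)-6-hydroxyphenyl]ethanone | CC(=O)c1c(O)cc(OCc2ccccc2)cc1OCc1ccccc1 | intermediate
11 | N,N-dimethylformamide dimethyl acetal | COC(OC)N(C)C | starting material
12 | (E)-1-[2,4-bis(benzyloxy)-6-hydroxyphenyl]-3-(dimethylamino)prop-2-en-1-one | CN(C)/C=C/C(=O)c1c(O)cc(OCc2ccccc2)cc1OCc1ccccc1 | intermediate
13 | iodine | II | starting material
14 | 5,7-bis(benzyloxy)-3-iodo-4H-chromen-4-one | O=c1c(I)coc2cc(OCc3ccccc3)cc(OCc3ccccc3)c12 | intermediate
15 | 5,7-bis(benzyloxy)-3-[4-hydroxy-3-(3-hydroxy-3-methylbutyl)phenyl]-4H-chromen-4-one | CC(C)(O)CCc1cc(-c2coc3cc(OCc4ccccc4)cc(OCc4ccccc4)c3c2=O)ccc1O | intermediate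
16 | 9-[5,7-bis(benzyloxy)-4-oxo-4H-chromen-3-yl]-2,2-dimethyl-1-oxaspiro[4.5]deca-7,9-dien-6-one (racemic, not isolated) | CC1(C)CCC2(O1)C=C(-c1coc3cc(OCc4ccccc4)cc(OCc4ccccc4)c3c1=O)C=CC2=O | intermediate
17 | 5,7-bis(benzyloxy)-3-(8-hydroxy-2,2-dimethylchroman-5-yl)-4H-chromen-4-one | CC1(C)CCc2c(-c3coc4cc(OCc5ccccc5)cc(OCc5ccccc5)c4c3=O)ccc(O)c2O1 | intermediate
18 | 5,7-dihydroxy-3-(8-hydroxy-2,2-dimethylchroman-5-yl)-4H-chromen-4-one | CC1(C)CCc2c(-c3coc4cc(O)cc(O)c4c3=O)ccc(O)c2O1 | target

**Totals**
Total step count: 9. Longest linear sequence: 6 steps (steps 1, 2, 3, 7, 8, 9 or steps 4, 5, 6, 7, 8, 9).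

**Steps most likely to fail**

Step 8 (proposed new method). Several processes could divert the cascade:
- capture of the oxidised phenol at the para carbon C1' by acetate;
- [4+2] dimerisation of the dienone before the shift;
- migration of oxygen instead of carbon, giving the isomeric chroman;
- further oxidation of the newly formed phenol if the shift starts while oxidant remains.

The fallback uses known chemistry only; it sets out from 3 and comes back at 17. Heating 3 with catalytic p-TsOH in toluene should close the ring by cyclodehydration to 2,2-dimethylchroman F1. Ortho-lithiation next to the ring oxygen (s-BuLi, TMEDA, Et2O, 0 °C), trapping with B(OMe)3 and oxidation (H2O2, NaOH) should give 2,2-dimethylchroman-8-ol F2. Bromination para to the free hydroxyl (NBS, MeCN, 0 °C) should give 5-bromo-2,2-dimethylchroman-8-ol F3. Miyaura borylation under the conditions of step 3 should give 2,2-dimethyl-5-(4,4,5,5-tetramethyl-1,3,2-dioxaborolan-2-yl)chroman-8-ol F4, and Suzuki coupling of F4 with 14 under the conditions of step 7 should give 17.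

Step 7. Aqueous base may open the pyranone ring of the iodochromone, and the electron-rich hydroxyaryl boronate may protodeboronate before transmetalation. The fallback replaces the basic boron coupling by a base-free tin coupling; it sets out from 5 and comes back at 15, and it also bypasses step 3. Stannylation of 5 (Me3SnSnMe3, Pd(PPh3)4, toluene, 100 °C) should give 2-(3-hydroxy-3-methylbutyl)-4-(trimethylstannyl)phenol F5. Stille coupling of F5 with 14 (Pd(PPh3)4, CuI, DMF, 60 °C) should give 15.

Step 9. The chromone C2=C3 double bond may be reduced before both benzyl ethers are cleaved. The fallback is a non-reductive Lewis-acid debenzylation; it sets out from 17 and comes back at 18 without any new compound. BCl3 with pentamethylbenzene as benzyl-cation scavenger (CH2Cl2, −78 °C) should cleave both aryl benzyl ethers, the chelated 5-O-benzyl first, and leave the C2=C3 bond untouched.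

**Further compounds**
F1 | step 8 | 2,2-dimethylchroman | CC1(C)CCc2ccccc2O1
F2 | step 8 | 2,2-dimethylchroman-8-ol | CC1(C)CCc2cccc(O)c2O1
F3 | step 8 | 5-bromo-2,2-dimethylchroman-8-ol | CC1(C)CCc2c(Br)ccc(O)c2O1
F4 | step 8 | 2,2-dimethyl-5-(4,4,5,5-tetramethyl-1,3,2-dioxaborolan-2-yl)chroman-8-ol | CC1(C)CCc2c(B3OC(C)(C)C(C)(C)O3)ccc(O)c2O1
F5 | step 7 | 2-(3-hydroxy-3-methylbutyl)-4-(trimethylstannyl)phenol | CC(C)(O)CCc1cc([Sn](C)(C)C)ccc1O
F0 | step 9 | none | none
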